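**Plan**

- Retrosynthetic cuts, in order: the thirteen O-benzyl bonds; the upper interflavan bond C4(gallocatechin)–C8(middle catechin); in the terminal catechin unit the ring C bond C4–C4a, then its ether bond O1–C2; last the bond C4(middle)–C8(terminal ring A).
- Enabling feature: ring A of the terminal unit is a phloroglucinol nucleus that already carries the middle unit at C8. C4a is therefore the only free carbon ortho to O1 and is activated by O1, O5 and O7, and the C4 methylene beside the C3 carbinol is the trace of a terminal oxirane opened at its CH2 end.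
- Forward: benzylated (+)-catechin is oxidised at C4 and C4-arylated with 3,5-bis(benzyloxy)phenol ortho to its OH. The phenol oxygen then opens a (2S,3S)-3-arylglycidol at the benzylic carbon, and the diol is closed to a terminal epoxide.
- Ring order: the 6-endo epoxide–arene Friedel–Crafts closure builds ring C of the terminal unit on the existing C4–aryl bond, so that bond becomes the 4→8 link; the gallocatechin unit is joined last at C8 of the middle unit, then all benzyl ethers are removed.
- Stereochemistry: C2/C3 of the top and middle units come from (+)-gallocatechin and (+)-catechin; both C4 centres arise by attack on the C4 cation anti to the 3-OH (3,4-trans); terminal C3 and C2 come from Sharpless asymmetric epoxidation and SN2 inversion at the benzylic epoxide carbon.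

Key step: step 9

Assumption: the DDQ-mediated C4 etherification is taken to give the 4β (4S) ethers 3 and 16; C4 is ionised again in steps 3 and 12, so its configuration has no consequence for the route.

**Route**

Step 1
Reactants: 1 (+)-catechin
Product: 2 5,7,3',4'-tetra-O-benzyl-(+)-catechin
Conditions: BnBr (4.4 equiv), K2CO3, DMF, 0 °C to rt
Reagents that add atoms: benzyl bromide BrCc1ccccc1
Why: Williamson etherification of the four phenolic hydroxyls, which are far more acidic than the secondary 3-OH, at a temperature low enough to limit C-benzylation and base-induced epimerisation at C2.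

Step 2
Reactants: 2 5,7,3',4'-tetra-O-benzyl-(+)-catechin
Product: 3 (2R,3S,4S)-5,7-bis(benzyloxy)-2-[3,4-bis(benzyloxy)phenyl]-4-(2-ethoxyethoxy)chroman-3-ol
Conditions: DDQ (2 equiv), 2-ethoxyethanol, CH2Cl2, rt
Reagents that add atoms: 2-ethoxyethanol CCOCCO
Why: DDQ-mediated benzylic C–H oxidation, in which hydride abstraction from C4 (activated by the 5,7-dioxygenated ring A) gives a quinone methide-type cation that the alcohol traps as the C4 ether.

Step 3
Reactants: 3 the C4 ether of step 2; 4 3,5-bis(benzyloxy)phenol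
Product: 5 (2R,3S)-5,7-bis(benzyloxy)-2-[3,4-bis(benzyloxy)phenyl]-4α-[2,4-bis(benzyloxy)-6-hydroxyphenyl]chroman-3-ol (2,3-trans, 3,4-trans)
Conditions: 4 (3 equiv), TMSOTf (0.2 equiv), CH2Cl2, −78 to −30 °C
Reagents that add atoms: none
Why: Lewis acid-mediated Friedel–Crafts alkylation (the reaction type of interflavan couplings and of phloroglucinol capture of flavan-4-yl cations), in which the C4 cation should be attacked by the excess phenol through the less hindered carbon ortho to its free OH and from the α face, anti to the 3-OH, which sets the 3,4-trans C4 centre.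

Step 4
Reactants: 6 3,4-bis(benzyloxy)benzaldehyde
Product: 7 ethyl (E)-3-[3,4-bis(benzyloxy)phenyl]prop-2-enoate
Conditions: (EtO)2P(O)CH2CO2Et, NaH, THF, 0 °C to rt
Reagents that add atoms: triethyl phosphonoacetate CCOC(=O)CP(=O)(OCC)OCC
Why: Horner–Wadsworth–Emmons olefination with a stabilised phosphonate should give the E-enoate.

Step 5
Reactants: 7 ethyl (E)-3-[3,4-bis(benzyloxy)phenyl]prop-2-enoate
Product: 8 (E)-3-[3,4-bis(benzyloxy)phenyl]prop-2-en-1-ol
Conditions: i-Bu2AlH (2.5 equiv), CH2Cl2, −78 °C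
Reagents that add atoms: none
Why: 1,2-reduction of the enoate by the aluminium hydride gives the E-allylic alcohol and leaves the benzyl ethers untouched.

Step 6
Reactants: 8 (E)-3-[3,4-bis(benzyloxy)phenyl]prop-2-en-1-ol
Product: 9 [(2S,3S)-3-[3,4-bis(benzyloxy)phenyl]oxiran-2-yl]methanol
Conditions: Ti(OiPr)4 (10 mol %), L-(+)-diisopropyl tartrate (12 mol %), t-BuOOH, 4 Å MS, CH2Cl2, −20 °C
Reagents that add atoms: tert-butyl hydroperoxide CC(C)(C)OO
Why: Katsuki–Sharpless asymmetric epoxidation, in which the L-(+)-tartrate titanium complex selects one face of the E-allylic alcohol and should give the (2S,3S)-epoxy alcohol, the source of both stereocentres of the terminal unit.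

Step 7
Reactants: 5 the C4-aryl phenol of step 3; 9 the (2S,3S)-epoxy alcohol
Product: 10 (2S,3R)-3-[3,4-bis(benzyloxy)phenyl]-3-(aryloxy)propane-1,2-diol, in which aryloxy is the phenol oxygen of 5
Conditions: Cs2CO3 (0.5 equiv), DMF, 70 °C
Reagents that add atoms: none
Why: base-mediated epoxide opening by a phenoxide (the aryloxy-propanediol synthesis from trans-3-arylglycidols), in which SN2 attack at the benzylic carbon, activated by the p-alkoxyaryl group, inverts it to the R configuration of the future C2 while the other epoxide carbon keeps its oxygen and becomes the future (S)-C3, the erythro pattern of a 2,3-trans flavan-3-ol.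

Step 8
Reactants: 10 the aryl ether diol of step 7
Product: 12 aryl ether of 5 with the (R)-[3,4-bis(benzyloxy)phenyl][(2S)-oxiran-2-yl]methyl group on the phenol oxygen, via primary tosylate 11 (not isolated)
Conditions: TsCl, Et3N, Bu2SnO (cat.), CH2Cl2, 0 °C; then K2CO3, MeOH, rt
Reagents that add atoms: none
Why: stannylene-catalysed selective sulfonylation of the primary hydroxyl of the 1,2-diol followed by intramolecular Williamson closure gives the terminal epoxide with retention at the secondary carbinol (its C–O bond is not broken), the hindered 3-OH of the flavan being left alone.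

Step 9
Reactants: 12 the aryl epoxy ether of step 8
Product: 13 5,7,3',4'-tetra-O-benzylcatechin-(4α→8)-5,7,3',4'-tetra-O-benzylcatechin
Conditions: AuCl3 (5 mol %), AgOTf (15 mol %), CH2Cl2, 0 °C to rt
Reagents that add atoms: none
Why: AgOTf abstracts chloride from AuCl3 to give an oxophilic trivalent gold triflate that binds the oxirane oxygen; the ring carbon ortho to the ether oxygen (the future C4a) attacks the terminal CH2, and rearomatisation with proton transfer to the C3 alkoxide releases the chroman-3-ol and the catalyst. The closest known reaction type is the gold-catalysed intramolecular Friedel–Crafts epoxide–arene cyclisation of aryl glycidyl ethers to chroman-3-ols. Ring C of the terminal unit closes in the 6-endo-tet mode through the bond C4–C4a; the alternative 5-exo attack at C3 would give a dihydrobenzofuran. No new stereocentre is formed: the C3–O bond is not broken, so C3 keeps the configuration from step 6 and C2 that from step 7, which gives the 2,3-trans terminal unit. The step needs 6-endo over 5-exo opening and attack by one ring carbon only: the first is secured by the unhindered primary terminus against a secondary C3 that is shielded and inductively deactivated by the neighbouring aryloxy-bearing C2, the second by the substrate, since the other carbon ortho to the ether oxygen carries the middle unit and the para carbon cannot reach the epoxide. The mild catalyst at room temperature is chosen so that the benzylic ether at C2 and the acid-labile C4–aryl bond are not ionised.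

Step 10
Reactants: 14 (+)-gallocatechin
Product: 15 5,7,3',4',5'-penta-O-benzyl-(+)-gallocatechin
Conditions: BnBr (5.5 equiv), K2CO3, DMF, 0 °C to rt
Reagents that add atoms: benzyl bromide BrCc1ccccc1
Why: Williamson etherification of the five phenolic hydroxyls, as in step 1.

Step 11
Reactants: 15 5,7,3',4',5'-penta-O-benzyl-(+)-gallocatechin
Product: 16 (2R,3S,4S)-5,7-bis(benzyloxy)-4-(2-ethoxyethoxy)-2-[3,4,5-tris(benzyloxy)phenyl]chroman-3-ol
Conditions: DDQ (2 equiv), 2-ethoxyethanol, CH2Cl2, rt
Reagents that add atoms: 2-ethoxyethanol CCOCCO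
Why: DDQ-mediated benzylic C4–H oxidation with trapping by the alcohol, as in step 2.

Step 12
Reactants: 13 the protected dimer of step 9; 16 the gallocatechin C4 ether
Product: 17 5,7,3',4',5'-penta-O-benzylgallocatechin-(4α→8)-5,7,3',4'-tetra-O-benzylcatechin-(4α→8)-5,7,3',4'-tetra-O-benzylcatechin
Conditions: 13 (1.5 equiv), TMSOTf (0.2 equiv), CH2Cl2, −78 °C
Reagents that add atoms: none
Why: Friedel–Crafts interflavan coupling, in which the gallocatechin C4 cation should be captured by C8 of the upper unit of 13 (the most nucleophilic free ring carbon, the C8 of the lower unit being occupied) from the α face anti to the 3-OH, which sets the second 3,4-trans C4 centre.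

Step 13
Reactants: 17 the trideca-O-benzyl trimer
Product: 18 gallocatechin-(4α→8)-catechin-(4α→8)-catechin (target)
Conditions: H2 (1 atm), Pd(OH)2/C, THF/MeOH/H2O, rt
Reagents that add atoms: none
Why: hydrogenolysis of the thirteen benzyl ethers under neutral conditions, which should leave the acid-labile interflavan bonds and all stereocentres intact.

**Compound list**

1 | (+)-catechin, (2R,3S)-2-(3,4-dihydroxyphenyl)chromane-3,5,7-triol | Oc1cc(O)c2c(c1)O[C@H](c1ccc(O)c(O)c1)[C@@H](O)C2 | starting material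
2 | 5,7,3',4'-tetra-O-benzyl-(+)-catechin | c1ccccc1COc1cc(OCc3ccccc3)c2c(c1)O[C@H](c1ccc(OCc3ccccc3)c(OCc3ccccc3)c1)[C@@H](O)C2 | intermediate
3 | (2R,3S,4S)-5,7-bis(benzyloxy)-2-[3,4-bis(benzyloxy)phenyl]-4-(2-ethoxyethoxy)chroman-3-ol (4β ether) | c1ccccc1COc1cc(OCc3ccccc3)c2c(c1)O[C@H](c1ccc(OCc3ccccc3)c(OCc3ccccc3)c1)[C@@H](O)[C@H]2OCCOCC | intermediate
4 | 3,5-bis(benzyloxy)phenol | Oc1cc(OCc2ccccc2)cc(OCc2ccccc2)c1 | starting material
5 | (2R,3S)-5,7-bis(benzyloxy)-2-[3,4-bis(benzyloxy)phenyl]-4α-[2,4-bis(benzyloxy)-6-hydroxyphenyl]chroman-3-ol (2,3-trans, 3,4-trans) | c1ccccc1COc1cc(OCc3ccccc3)c2c(c1)O[C@H](c1ccc(OCc3ccccc3)c(OCc3ccccc3)c1)[C@@H](O)[C@@H]2c1c(O)cc(OCc2ccccc2)cc1OCc1ccccc1 | intermediate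
6 | 3,4-bis(benzyloxy)benzaldehyde | O=Cc1ccc(OCc2ccccc2)c(OCc2ccccc2)c1 | starting material
7 | ethyl (E)-3-[3,4-bis(benzyloxy)phenyl]prop-2-enoate | CCOC(=O)/C=C/c1ccc(OCc2ccccc2)c(OCc2ccccc2)c1 | intermediate
8 | (E)-3-[3,4-bis(benzyloxy)phenyl]prop-2-en-1-ol | OC/C=C/c1ccc(OCc2ccccc2)c(OCc2ccccc2)c1 | intermediate
9 | [(2S,3S)-3-[3,4-bis(benzyloxy)phenyl]oxiran-2-yl]methanol | OC[C@@H]1O[C@H]1c1ccc(OCc2ccccc2)c(OCc2ccccc2)c1 | intermediate
10 | compound 5 etherified at its phenol oxygen with the (1R,2S)-1-[3,4-bis(benzyloxy)phenyl]-2,3-dihydroxypropyl group | c1ccccc1COc1cc(OCc3ccccc3)c2c(c1)O[C@H](c1ccc(OCc3ccccc3)c(OCc3ccccc3)c1)[C@@H](O)[C@@H]2c1c(O[C@H](c2ccc(OCc3ccccc3)c(OCc3ccccc3)c2)[C@@H](O)CO)cc(OCc2ccccc2)cc1OCc1ccccc1 | intermediate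
11 | primary p-toluenesulfonate of diol 10 | c1ccccc1COc1cc(OCc3ccccc3)c2c(c1)O[C@H](c1ccc(OCc3ccccc3)c(OCc3ccccc3)c1)[C@@H](O)[C@@H]2c1c(O[C@H](c2ccc(OCc3ccccc3)c(OCc3ccccc3)c2)[C@@H](O)COS(=O)(=O)c2ccc(C)cc2)cc(OCc2ccccc2)cc1OCc1ccccc1 | intermediate (not isolated)
12 | compound 5 etherified at its phenol oxygen with the (R)-[3,4-bis(benzyloxy)phenyl][(2S)-oxiran-2-yl]methyl group | c1ccccc1COc1cc(OCc3ccccc3)c2c(c1)O[C@H](c1ccc(OCc3ccccc3)c(OCc3ccccc3)c1)[C@@H](O)[C@@H]2c1c(O[C@H](c2ccc(OCc3ccccc3)c(OCc3ccccc3)c2)[C@@H]2CO2)cc(OCc2ccccc2)cc1OCc1ccccc1 | intermediate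
13 | 5,7,3',4'-tetra-O-benzylcatechin-(4α→8)-5,7,3',4'-tetra-O-benzylcatechin | c1ccccc1COc1cc(OCc3ccccc3)c2c(c1)O[C@H](c1ccc(OCc3ccccc3)c(OCc3ccccc3)c1)[C@@H](O)[C@@H]2c1c(OCc2ccccc2)cc(OCc2ccccc2)c2c1O[C@H](c1ccc(OCc3ccccc3)c(OCc3ccccc3)c1)[C@@H](O)C2 | intermediate
14 | (+)-gallocatechin, (2R,3S)-2-(3,4,5-trihydroxyphenyl)chromane-3,5,7-triol | Oc1cc(O)c2c(c1)O[C@H](c1cc(O)c(O)c(O)c1)[C@@H](O)C2 | starting material
15 | 5,7,3',4',5'-penta-O-benzyl-(+)-gallocatechin | c1ccccc1COc1cc(OCc3ccccc3)c2c(c1)O[C@H](c1cc(OCc3ccccc3)c(OCc3ccccc3)c(OCc3ccccc3)c1)[C@@H](O)C2 | intermediate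
16 | (2R,3S,4S)-5,7-bis(benzyloxy)-4-(2-ethoxyethoxy)-2-[3,4,5-tris(benzyloxy)phenyl]chroman-3-ol (4β ether) | c1ccccc1COc1cc(OCc3ccccc3)c2c(c1)O[C@H](c1cc(OCc3ccccc3)c(OCc3ccccc3)c(OCc3ccccc3)c1)[C@@H](O)[C@H]2OCCOCC | intermediate
17 | 5,7,3',4',5'-penta-O-benzylgallocatechin-(4α→8)-5,7,3',4'-tetra-O-benzylcatechin-(4α→8)-5,7,3',4'-tetra-O-benzylcatechin | c1ccccc1COc1cc(OCc3ccccc3)c2c(c1)O[C@H](c1cc(OCc3ccccc3)c(OCc3ccccc3)c(OCc3ccccc3)c1)[C@@H](O)[C@@H]2c1c(OCc2ccccc2)cc(OCc2ccccc2)c2c1O[C@H](c1ccc(OCc3ccccc3)c(OCc3ccccc3)c1)[C@@H](O)[C@@H]2c1c(OCc2ccccc2)cc(OCc2ccccc2)c2c1O[C@H](c1ccc(OCc3ccccc3)c(OCc3ccccc3)c1)[C@@H](O)C2 | intermediate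
18 | gallocatechin-(4α→8)-catechin-(4α→8)-catechin | Oc1cc(O)c2c(c1)O[C@H](c1cc(O)c(O)c(O)c1)[C@@H](O)[C@@H]2c1c(O)cc(O)c2c1O[C@H](c1ccc(O)c(O)c1)[C@@H](O)[C@@H]2c1c(O)cc(O)c2c1O[C@H](c1ccc(O)c(O)c1)[C@@H](O)C2 | target

**Count**

Total steps: 13. Longest linear sequence: 8 steps (steps 1, 2, 3, 7, 8, 9, 12, 13).

**Steps most likely to fail, with fallbacks**

Step 7. The hindered ortho-substituted phenoxide of 5 may open the epoxide so slowly that Payne rearrangement of the glycidol and attack at the wrong carbon take over. The fallback forms the same C–O bond by Mitsunobu inversion instead; it sets out from aldehyde 6 and phenol 5 and comes back at epoxide 12, bypassing 10 and 11. Vinylmagnesium bromide is added to 6 to give racemic 1-[3,4-bis(benzyloxy)phenyl]prop-2-en-1-ol F1. Sharpless kinetic resolution with D-(−)-diisopropyl tartrate, Ti(OiPr)4 and t-BuOOH gives the erythro epoxy alcohol (R)-[3,4-bis(benzyloxy)phenyl][(2S)-oxiran-2-yl]methanol F2. Mitsunobu inversion with 4-nitrobenzoic acid gives the threo ester (S)-[3,4-bis(benzyloxy)phenyl][(2S)-oxiran-2-yl]methyl 4-nitrobenzoate F3, and methanolysis (K2CO3, MeOH) gives the threo alcohol (S)-[3,4-bis(benzyloxy)phenyl][(2S)-oxiran-2-yl]methanol F4. Mitsunobu etherification of 5 with F4 (PPh3, DIAD, the alcohol activated before 5 is added so that the 3-OH of 5 is not engaged) inverts the carbinol and gives 12.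

Step 3. The flavan-4-yl cation may be taken up by the ring carbon para to the phenol OH, or stay on oxygen, which would put the later ether oxygen in the wrong place relative to the interflavan carbon. The fallback removes the regiochemical question by symmetry; it sets out from 3 and comes back at 5. Coupling of 3 with phloroglucinol (BF3·OEt2, THF/CH2Cl2), whose three ring carbons are equivalent, gives (2R,3S)-5,7-bis(benzyloxy)-2-[3,4-bis(benzyloxy)phenyl]-4α-(2,4,6-trihydroxyphenyl)chroman-3-ol F5. Controlled dibenzylation (BnBr 2 equiv, K2CO3, DMF) at the unhindered para hydroxyl and at one of the two equivalent ortho hydroxyls gives 5.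

Step 9. The Lewis acid may open the epoxide in the 5-exo mode or ionise the benzylic ether at C2 and the C4–aryl bond before ring closure. The fallback gives up the late ring closure and takes the terminal unit from the chiral pool; it sets out from 3 and 2 and comes back at 13. Coupling of 3 with an excess of 2 (TMSOTf, CH2Cl2, −78 °C), a Friedel–Crafts reaction at C8 of 2, gives 13 directly. This fallback makes no new compound (F0).

**Further compounds**

F1 | step 7 | rac-1-[3,4-bis(benzyloxy)phenyl]prop-2-en-1-ol | OC(C=C)c1ccc(OCc2ccccc2)c(OCc2ccccc2)c1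
F2 | step 7 | (R)-[3,4-bis(benzyloxy)phenyl][(2S)-oxiran-2-yl]methanol | O[C@H](c1ccc(OCc2ccccc2)c(OCc2ccccc2)c1)[C@@H]1CO1
F3 | step 7 | (S)-[3,4-bis(benzyloxy)phenyl][(2S)-oxiran-2-yl]methyl 4-nitrobenzoate | O=C(O[C@@H](c1ccc(OCc2ccccc2)c(OCc2ccccc2)c1)[C@@H]1CO1)c1ccc(cc1)[N+](=O)[O-]
F4 | step 7 | (S)-[3,4-bis(benzyloxy)phenyl][(2S)-oxiran-2-yl]methanol | O[C@@H](c1ccc(OCc2ccccc2)c(OCc2ccccc2)c1)[C@@H]1CO1
F5 | step 3 | (2R,3S)-5,7-bis(benzyloxy)-2-[3,4-bis(benzyloxy)phenyl]-4α-(2,4,6-trihydroxyphenyl)chroman-3-ol | c1ccccc1COc1cc(OCc3ccccc3)c2c(c1)O[C@H](c1ccc(OCc3ccccc3)c(OCc3ccccc3)c1)[C@@H](O)[C@@H]2c1c(O)cc(O)cc1O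
F0 | step 9 | none | none
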